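The benzo ring of the benzofuran is disconnected at C7–C7a and C4–C5, so that C4 is the formyl carbon of a 3-formylfuran and C5, C6 and C7 (with the C5 carbonyl carbon) come from dimethyl succinate. The route exploits the meta relationship of the C7 oxygen and the C5 carbonyl carbon on the benzo ring: after a Stobbe condensation, one operation in hot acetic anhydride acylates the only free furan position (the alpha carbon that becomes C7a), closes and aromatises the carbocycle and delivers C7–O as an acetate. The precursor is an (E)-alkylidene succinic half-ester carried at C3 of a 4-methyl-5-(3,4,5-trimethoxyphenyl)furan whose C2 is unsubstituted.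

Key step: step 7

Assumption: the transient cycloadduct of step 1 and the lactone of step 6 form as racemates (the lactone as a diastereomer mixture) and are drawn without stereodescriptors; the target has no stereocentre.

Step 1
Reactants: 1 4-phenyloxazole; 2 ethyl but-2-ynoate
Product: 4 ethyl 4-methylfuran-3-carboxylate, via oxazabicycloheptadiene cycloadduct 3 (not isolated)
Conditions: neat, sealed tube, 210 °C; distillation
Reagents that add atoms: none
Why: The oxazole reacts as an azadiene across its C2 and C5 in a thermal Diels–Alder reaction with the alkynoate, and the bridged adduct fragments by retro-Diels–Alder loss of benzonitrile, either orientation of addition giving the same 3,4-disubstituted furan.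

Step 2
Reactants: 4 ethyl 4-methylfuran-3-carboxylate
Product: 5 ethyl 5-bromo-4-methylfuran-3-carboxylate
Conditions: NBS (1.05 equiv), DMF, 0 °C to rt, dark
Reagents that add atoms: N-bromosuccinimide, O=C1CCC(=O)N1Br
Why: Electrophilic aromatic bromination should occur at the alpha carbon remote from the ester (C5), because the cation formed there is stabilised by the ring oxygen and the adjacent methyl group and avoids placing charge on the ester-bearing carbon.

Step 3
Reactants: 5 ethyl 5-bromo-4-methylfuran-3-carboxylate; 6 3,4,5-trimethoxyphenylboronic acid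
Product: 7 ethyl 4-methyl-5-(3,4,5-trimethoxyphenyl)furan-3-carboxylate
Conditions: Pd(PPh3)4 (5 mol %), aq. Na2CO3, DME, 85 °C
Reagents that add atoms: none
Why: Suzuki–Miyaura cross-coupling: the 2-bromofuran C–Br bond adds readily to zerovalent palladium and the electron-rich arylboronic acid transmetallates under aqueous carbonate, which the ethyl ester tolerates.

Step 4
Reactants: 7 ethyl 4-methyl-5-(3,4,5-trimethoxyphenyl)furan-3-carboxylate
Product: 8 [4-methyl-5-(3,4,5-trimethoxyphenyl)furan-3-yl]methanol
Conditions: i-Bu2AlH (DIBAL-H, 2.5 equiv), CH2Cl2, −78 to 0 °C; aq. potassium sodium tartrate (KNaC4H4O6)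
Reagents that add atoms: none
Why: DIBAL-H reduction of the conjugated ester to the primary alcohol should proceed cleanly, since the furan, the aryl ethers and the biaryl bond are inert to hydride.

Step 5
Reactants: 8 [4-methyl-5-(3,4,5-trimethoxyphenyl)furan-3-yl]methanol
Product: 9 4-methyl-5-(3,4,5-trimethoxyphenyl)furan-3-carbaldehyde
Conditions: activated MnO2 (excess), CH2Cl2, rt
Reagents that add atoms: none
Why: MnO2 oxidation of a furylmethyl (benzylic-type) alcohol stops at the aldehyde and does not attack the electron-rich furan.

Step 6
Reactants: 9 4-methyl-5-(3,4,5-trimethoxyphenyl)furan-3-carbaldehyde; 10 dimethyl succinate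
Product: 12 (E)-3-(methoxycarbonyl)-4-[4-methyl-5-(3,4,5-trimethoxyphenyl)furan-3-yl]but-3-enoic acid, via paraconate lactone 11 (not isolated)
Conditions: NaOMe (2.2 equiv), MeOH, reflux; then 1 M HCl
Reagents that add atoms: none
Why: Stobbe condensation: the succinate enolate adds to the aldehyde, the aldolate lactonises, and irreversible E1cB opening of the lactone gives the half-ester carboxylate, the (E)-alkene (furan trans to CO2Me, cis to CH2CO2H) being favoured because it keeps the furan away from the ester and the ester conjugated and coplanar.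

Step 7
Reactants: 12 (E)-3-(methoxycarbonyl)-4-[4-methyl-5-(3,4,5-trimethoxyphenyl)furan-3-yl]but-3-enoic acid
Product: 15 methyl 7-acetoxy-3-methyl-2-(3,4,5-trimethoxyphenyl)benzofuran-5-carboxylate, via mixed acetic anhydride 13 (not isolated), via 6H-benzofuran-7-one keto ester 14 (not isolated)
Conditions: Ac2O, NaOAc, reflux (ca. 140 °C)
Reagents that add atoms: acetic anhydride, CC(=O)OC(C)=O
Why: Acetic anhydride converts the acid into the mixed anhydride 13, whose acyl carbon is attacked by the electron-rich furan alpha carbon (or 13 loses acetic acid to a dienylketene that closes by six-electron electrocyclisation) to give, with loss of acetic acid, the 6H-benzofuran-7-one 14; acetate removes a proton from its C6 methylene and the aromatic enolate so formed is O-acetylated at once by the excess anhydride, so that the C7 oxygen emerges directly as acetate 15. The closest known reaction type is the Stobbe/Ac2O–NaOAc benzannulation that turns aryl and heteroaryl aldehydes into acetoxy-substituted benzo-fused esters. The benzo ring closes in a 6-exo-trig mode at the acyl carbon, forming C7–C7a with the furan C2=C3 bond inside the new six-membered ring. No stereocentre is formed, so no stereocontrol element is required. The step needs attack at one furan position and a cis arrangement of chain and ring: the alpha carbon next to the side chain is the only unsubstituted furan carbon (the other neighbour carries the methyl group), and the (E)-alkene holds the CH2CO2H arm on the furan side. Aromatisation to the benzofuran should drive the sequence forward.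

Step 8
Reactants: 15 methyl 7-acetoxy-3-methyl-2-(3,4,5-trimethoxyphenyl)benzofuran-5-carboxylate
Product: 17 methyl 7-methoxy-3-methyl-2-(3,4,5-trimethoxyphenyl)benzofuran-5-carboxylate, via 7-hydroxybenzofuran ester 16 (not isolated)
Conditions: K2CO3, MeOH, rt; evaporate; then MeI, DMF, rt
Reagents that add atoms: iodomethane, CI
Why: Carbonate-promoted methanolysis (transesterification) removes the aryl acetate as methyl acetate while exchange at the methyl ester is degenerate, and the phenoxide of 16 is then O-methylated by MeI in a Williamson ether synthesis.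

Step 9
Reactants: 17 methyl 7-methoxy-3-methyl-2-(3,4,5-trimethoxyphenyl)benzofuran-5-carboxylate
Product: 18 [7-methoxy-3-methyl-2-(3,4,5-trimethoxyphenyl)benzofuran-5-yl]methanol
Conditions: i-Bu2AlH (DIBAL-H, 2.5 equiv), CH2Cl2, −78 to 0 °C; aq. potassium sodium tartrate (KNaC4H4O6)
Reagents that add atoms: none
Why: DIBAL-H reduction of the aryl methyl ester to the benzylic alcohol leaves the aryl methyl ethers and the benzofuran untouched.

Step 10
Reactants: 18 [7-methoxy-3-methyl-2-(3,4,5-trimethoxyphenyl)benzofuran-5-yl]methanol
Product: 19 Ocophyllal B, 7-methoxy-3-methyl-2-(3,4,5-trimethoxyphenyl)benzofuran-5-carbaldehyde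
Conditions: activated MnO2 (excess), CH2Cl2, rt
Reagents that add atoms: none
Why: MnO2 oxidation of the benzylic alcohol should stop at the aryl aldehyde without over-oxidation or damage to the electron-rich rings.

Compound list
1 | 4-phenyloxazole | c1ccc(-c2cocn2)cc1 | starting material
2 | ethyl but-2-ynoate | CC#CC(=O)OCC | starting material
3 | ethyl 5-methyl-3-phenyl-7-oxa-2-azabicyclo[2.2.1]hepta-2,5-diene-6-carboxylate (racemic; the regioisomeric adduct would give the same furan) | CCOC(=O)C1=C(C)C2OC1N=C2c1ccccc1 | intermediate (not isolated)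
4 | ethyl 4-methylfuran-3-carboxylate | CCOC(=O)c1cocc1C | intermediate
5 | ethyl 5-bromo-4-methylfuran-3-carboxylate | CCOC(=O)c1coc(Br)c1C | intermediate
6 | 3,4,5-trimethoxyphenylboronic acid | COc1cc(B(O)O)cc(OC)c1OC | starting material
7 | ethyl 4-methyl-5-(3,4,5-trimethoxyphenyl)furan-3-carboxylate | CCOC(=O)c1coc(-c2cc(OC)c(OC)c(OC)c2)c1C | intermediate
8 | [4-methyl-5-(3,4,5-trimethoxyphenyl)furan-3-yl]methanol | OCc1coc(-c2cc(OC)c(OC)c(OC)c2)c1C | intermediate
9 | 4-methyl-5-(3,4,5-trimethoxyphenyl)furan-3-carbaldehyde | O=Cc1coc(-c2cc(OC)c(OC)c(OC)c2)c1C | intermediate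
10 | dimethyl succinate | COC(=O)CCC(=O)OC | starting material
11 | methyl 2-[4-methyl-5-(3,4,5-trimethoxyphenyl)furan-3-yl]-5-oxooxolane-3-carboxylate (racemic diastereomer mixture) | COC(=O)C1CC(=O)OC1c1coc(-c2cc(OC)c(OC)c(OC)c2)c1C | intermediate (not isolated)
12 | (E)-3-(methoxycarbonyl)-4-[4-methyl-5-(3,4,5-trimethoxyphenyl)furan-3-yl]but-3-enoic acid | COC(=O)/C(CC(=O)O)=C/c1coc(-c2cc(OC)c(OC)c(OC)c2)c1C | intermediate
13 | acetic (E)-3-(methoxycarbonyl)-4-[4-methyl-5-(3,4,5-trimethoxyphenyl)furan-3-yl]but-3-enoic anhydride | COC(=O)/C(CC(=O)OC(C)=O)=C/c1coc(-c2cc(OC)c(OC)c(OC)c2)c1C | intermediate (not isolated)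
14 | methyl 3-methyl-7-oxo-2-(3,4,5-trimethoxyphenyl)-6,7-dihydrobenzofuran-5-carboxylate (keto tautomer of the phenol) | COC(=O)C1=Cc2c(C)c(-c3cc(OC)c(OC)c(OC)c3)oc2C(=O)C1 | intermediate (not isolated)
15 | methyl 7-acetoxy-3-methyl-2-(3,4,5-trimethoxyphenyl)benzofuran-5-carboxylate | COC(=O)c1cc(OC(C)=O)c2oc(-c3cc(OC)c(OC)c(OC)c3)c(C)c2c1 | intermediate
16 | methyl 7-hydroxy-3-methyl-2-(3,4,5-trimethoxyphenyl)benzofuran-5-carboxylate | COC(=O)c1cc(O)c2oc(-c3cc(OC)c(OC)c(OC)c3)c(C)c2c1 | intermediate (not isolated)
17 | methyl 7-methoxy-3-methyl-2-(3,4,5-trimethoxyphenyl)benzofuran-5-carboxylate | COC(=O)c1cc(OC)c2oc(-c3cc(OC)c(OC)c(OC)c3)c(C)c2c1 | intermediate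
18 | [7-methoxy-3-methyl-2-(3,4,5-trimethoxyphenyl)benzofuran-5-yl]methanol | OCc1cc(OC)c2oc(-c3cc(OC)c(OC)c(OC)c3)c(C)c2c1 | intermediate
19 | Ocophyllal B, 7-methoxy-3-methyl-2-(3,4,5-trimethoxyphenyl)benzofuran-5-carbaldehyde | COc1cc(-c2oc3c(OC)cc(C=O)cc3c2C)cc(OC)c1OC | target

Total step count: 10. Longest linear sequence: 10 steps (1 and 2 to 19).

Steps most likely to fail

Step 7. The hot anhydride medium may degrade the furan, or the mixed anhydride may acylate intermolecularly and oligomerise instead of closing the ring. The fallback sets out from 12 and separates activation from ring closure. Oxalyl chloride with catalytic DMF in CH2Cl2 at 0 °C should give the acid chloride methyl (E)-4-chloro-2-{[4-methyl-5-(3,4,5-trimethoxyphenyl)furan-3-yl]methylidene}-4-oxobutanoate F1. SnCl4 in CH2Cl2 at −78 to 0 °C should then effect an intramolecular Friedel–Crafts acylation at the free furan alpha carbon to keto ester 14, which tautomerises on aqueous work-up to the phenol. The fallback comes back to the route at 16, which is here isolated and methylated with MeI and K2CO3 in DMF as in the second stage of step 8 to give 17.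

Step 6. The condensation may stall at the hindered furan aldehyde, the succinate may self-condense, or the alkene geometry may erode. The fallback sets out from 9 and replaces the Stobbe condensation by a Horner–Wadsworth–Emmons olefination with differentiated esters. Trimethyl phosphonoacetate is alkylated with tert-butyl bromoacetate (NaH, THF) to the phosphonosuccinate 4-tert-butyl 1-methyl 2-(dimethoxyphosphoryl)butanedioate F2. Its sodium anion (NaH, THF, 0 °C to rt) should olefinate 9 to the diester 4-tert-butyl 1-methyl (E)-2-{[4-methyl-5-(3,4,5-trimethoxyphenyl)furan-3-yl]methylidene}butanedioate F3. Cleavage of the tert-butyl ester with CF3CO2H in CH2Cl2 at 0 °C to rt, with loss of 2-methylpropene, comes back to the route at 12.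

Step 2. Regiocontrol may be lost, with attack at both alpha carbons, over-bromination or radical attack at the methyl group. The fallback sets out from 4 and uses exhaustive halogenation followed by directed removal of the unwanted halogen. Excess NBS (2.2 equiv, DMF, 40 °C) should give ethyl 2,5-dibromo-4-methylfuran-3-carboxylate F4. Ester-assisted bromine–magnesium exchange at the carbon next to the ester (i-PrMgCl·LiCl, THF, −40 °C), then protonation with MeOH, comes back to the route at 5.

Further compounds
F1 | step 7 | methyl (E)-4-chloro-2-{[4-methyl-5-(3,4,5-trimethoxyphenyl)furan-3-yl]methylidene}-4-oxobutanoate | COC(=O)/C(CC(=O)Cl)=C/c1coc(-c2cc(OC)c(OC)c(OC)c2)c1C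
F2 | step 6 | 4-tert-butyl 1-methyl 2-(dimethoxyphosphoryl)butanedioate (racemic) | COC(=O)C(CC(=O)OC(C)(C)C)P(=O)(OC)OC
F3 | step 6 | 4-tert-butyl 1-methyl (E)-2-{[4-methyl-5-(3,4,5-trimethoxyphenyl)furan-3-yl]methylidene}butanedioate | COC(=O)/C(CC(=O)OC(C)(C)C)=C/c1coc(-c2cc(OC)c(OC)c(OC)c2)c1C
F4 | step 2 | ethyl 2,5-dibromo-4-methylfuran-3-carboxylate | CCOC(=O)c1c(Br)oc(Br)c1C
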